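3 questions stand on this flask, a racemate with a single-handed catalyst, and we read every substrate reading from the symmetric zero of 50%, where nothing has yet gone from either hand.

| flask | left-handed substrate | right-handed substrate | solid reagent | free catalyst | added ligand | remark | time |
|---|---|---|---|---|---|---|---|
| theta | 0.11 M | 0.11 M | 0.102 M | 26 mM | 22 mM | run made earlier |  |
| alpha | 0.26 M | 0.26 M | 0.102 M | 26 mM | 22 mM | run made earlier |  |
| gamma | 0.17 M | 0.17 M | 0.102 M | 26 mM | 33 mM | run made earlier |  |
| flask | 0.17 M | 0.17 M | 0.102 M | 26 mM | 22 mM |  | 2.0 h |

- theta (time / min: left-handed substrate / %, right-handed substrate / %): 8.00: 49.1, 41.4; 12.0: 50.3, 41.0; 20.0: 49.7, 40.0; 25.0: 49.0, 40.0; 40.0: 49.9, 39.5; 60.0: 49.6, 39.4; 90.0: 48.9, 38.3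
- alpha (time / min: left-handed substrate / %, right-handed substrate / %): 8.00: 50.2, 45.8; 12.0: 49.9, 45.6; 20.0: 49.9, 45.8; 25.0: 49.5, 45.9; 40.0: 50.5, 45.3; 60.0: 49.0, 44.8; 90.0: 49.6, 43.5
- gamma (time / min: left-handed substrate / %, right-handed substrate / %): 8.00: 49.5, 43.8; 15.0: 49.6, 43.2; 25.0: 49.6, 43.4; 50.0: 49.9, 43.0; 90.0: 50.0, 42.4

(readings scatter by 0.3 percentage points)

- free catalyst is single-handed; left-handed substrate and right-handed substrate are mirror images of each other, charged as a racemate, each of them at the stated concentration
- given per volume of solution although it is solid: solid reagent
- at the start none of the solid reagent is in solution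
- an excess is the difference of the two amounts in percent of their sum
- an excess is below zero if the other one leads

1. part of the left-handed substrate and right-handed substrate charged together that has reacted at 2.0 h
2. excess of left-handed product over right-handed product in the product at 2.0 h
3. excess of right-handed substrate over left-handed substrate among what is left of the two at 2.0 h

1. We first take the drop of the right-handed substrate at the first reading as product. But it comes to 18.9 mM in theta, 21.8 mM in alpha and 21.1 mM in gamma, although alpha has 2.36 times theta's substrate.

2. So we read this drop as substrate held on the catalyst, one per catalyst, since in each of the three runs it stays below the 26 mM charged, filling 81.1% of it in gamma. The holding share, c(free catalyst) over c(left-handed substrate) + c(right-handed substrate), all as charged, is 7.65% in our flask, and what is held is not product.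

3. Could the later creep be held too? Not wholly in alpha, whose drop at the last reading reaches 33.8 mM, more than the 26 mM of catalyst charged there. So we take the creep as product, at the mean of theta and alpha, whose ligand matches our flask and whose substrate brackets it: 0.115 mM min⁻¹. That gives an estimate of 3.77% of product by 2.0 h.

4. Our own reckoning is therefore a loss near 9.97% and eS near −11.1%. For eP we commit to the sign alone, right-handed product leading, since at the last reading of theta the left-handed substrate, at 48.9%, has lost less than the right-handed substrate, at 38.3%, while a loss that small in the left-handed substrate is hard to size against a scatter of 0.3 percentage points.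

The forecast differs: 9.5%, −91% and −9.6%, on the ground “about 1 mM of left-handed substrate goes with it, so selectivity is about 20:1”.

The flask gives 10.3%, −36.3% and −9.67%, so the forecast's eP of −91% is where the two part.

    free catalyst + left-handed substrate ⇌ catalyst intermediate A (K = 2.80 M⁻¹, k = 202 M⁻¹ h⁻¹)
    free catalyst + right-handed substrate ⇌ catalyst intermediate B (K = 75.0 M⁻¹, k = 178 M⁻¹ h⁻¹)
    partner + catalyst intermediate A → free catalyst + left-handed product (k = 27.1 M⁻¹ h⁻¹)
    partner + catalyst intermediate B → free catalyst + right-handed product (k = 8.96 M⁻¹ h⁻¹)
    left-handed product ⇌ right-handed product (k = 0.566 h⁻¹)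
    solid reagent ⇌ partner, rate k6*(cs6 - [partner]) while solid is left; crystals form when [partner] > cs6 (solubility = 0.0850 M, k = 0.565 h⁻¹)
    free catalyst + added ligand ⇌ idle complex (K = 140 M⁻¹, k = 20.8 M⁻¹ h⁻¹)

At 2.00 h in the flask catalyst intermediate B, the resting state, stands at 79.6% of the catalyst and catalyst intermediate A at 4.13%, so the holding share takes 6.40% of the substrates charged and leaves 3.90% of the loss, against products of 1.25% left-handed and 2.67% right-handed.

In the neighbour flask with 0.065 M of free catalyst the holding share is 19.1%, and filled as in gamma it takes 15.5%. That flask's computed loss of 23.7% then leaves 8.20%, and its products stand at 8.28%.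

(Readings and results stem from a simulated flask on assumed constants, noise included.)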